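**Retrosynthetic overview**
- Target ⇐ one-pot hydrogenation, hydrogenolysis and reductive N-methylation of a Cbz-protected 2-aryl-1,2,5,6-tetrahydropyridine carried on 7,4'-di-O-benzylnaringenin.
- C-6–C-2(piperidine) bond ⇐ aromatic Claisen ([3,3]) shift of the 5-O-(1-Cbz-1,2,3,4-tetrahydropyridin-4-yl) ether. C-6 is the only open ortho position, and the suprafacial shift copies the ether configuration at C-4 onto the new benzylic carbon.
- Allyl aryl ether ⇐ enecarbamate formation from a 2-methoxy N,O-acetal, after Mitsunobu inversion of a (4R)-4-hydroxypiperidine carbamate at the chelated 5-OH.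
- Ring order: the piperidine ring is made first, by reductive lactamisation of ethyl (3R)-4-cyano-3-hydroxybutanoate. Rings A, B, C and the flavanone C-2 centre are taken intact from (2S)-naringenin; no other ring is formed.

Assumption: (2S)-naringenin and ethyl (3R)-4-cyano-3-hydroxybutanoate are bought as single enantiomers; the N,O-acetal carbon of compounds 6, 7, 8 and 11 is an epimer mixture that is erased in step 7 and is left undefined.

**Step 1**
Reactants: 1 ethyl (3R)-4-cyano-3-hydroxybutanoate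
Product: 3 (4R)-4-hydroxypiperidin-2-one, via ethyl (3R)-5-amino-3-hydroxypentanoate 2 (not isolated)
Conditions: H2 (5 bar), Raney Ni, NH3/MeOH, 50 °C
Reagents that add atoms: none
Why: Catalytic nitrile hydrogenation gives the primary amine, which closes onto the ethyl ester (lactamisation) without touching the carbinol centre.

**Step 2**
Reactants: 3 (4R)-4-hydroxypiperidin-2-one
Product: 4 (4R)-4-[(tert-butyldimethylsilyl)oxy]piperidin-2-one
Conditions: TBSCl, imidazole, DMF, rt
Reagents that add atoms: tert-butyldimethylsilyl chloride, CC(C)(C)[Si](C)(C)Cl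
Why: Standard O-silylation masks the alcohol so that only the lactam N–H is acylated in the next step.

**Step 3**
Reactants: 4 (4R)-4-[(tert-butyldimethylsilyl)oxy]piperidin-2-one
Product: 5 benzyl (4R)-4-[(tert-butyldimethylsilyl)oxy]-2-oxopiperidine-1-carboxylate
Conditions: n-BuLi, THF, −78 °C; then CbzCl, −78 → −40 °C
Reagents that add atoms: benzyl chloroformate, O=C(Cl)OCc1ccccc1
Why: N-Acylation of the lithiated lactam gives an imide-type carbonyl that is activated for partial hydride reduction and carries a group removable by hydrogenolysis.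

**Step 4**
Reactants: 5 benzyl (4R)-4-[(tert-butyldimethylsilyl)oxy]-2-oxopiperidine-1-carboxylate
Product: 8 benzyl (4R)-4-hydroxy-2-methoxypiperidine-1-carboxylate, via 2-hydroxy carbamate 6 (not isolated), via 2-methoxy silyl ether 7 (not isolated)
Conditions: LiEt3BH, THF, −78 °C; then HCl/MeOH, −78 °C → rt
Reagents that add atoms: methanol, CO
Why: Hydride stops at the N-acyl hemiaminal, and acidic methanol converts it through the N-acyliminium ion into the N,O-acetal while cleaving the silyl ether; C-4 is untouched.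

**Step 5**
Reactants: 9 (2S)-naringenin, (2S)-5,7-dihydroxy-2-(4-hydroxyphenyl)chroman-4-one
Product: 10 (2S)-7-(benzyloxy)-2-[4-(benzyloxy)phenyl]-5-hydroxychroman-4-one
Conditions: BnOH (2.2 equiv), PPh3, DIAD, THF, 0 °C → rt
Reagents that add atoms: benzyl alcohol, OCc1ccccc1
Why: Mitsunobu etherification takes the two acidic, unchelated phenols (7-OH, 4'-OH) and leaves the hydrogen-bonded 5-OH, under neutral conditions that avoid base-induced chalcone opening and loss of C-2.

**Step 6**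
Reactants: 8 benzyl (4R)-4-hydroxy-2-methoxypiperidine-1-carboxylate; 10 (2S)-7-(benzyloxy)-2-[4-(benzyloxy)phenyl]-5-hydroxychroman-4-one
Product: 11 benzyl (4S)-4-{[(2S)-7-(benzyloxy)-2-[4-(benzyloxy)phenyl]-4-oxochroman-5-yl]oxy}-2-methoxypiperidine-1-carboxylate
Conditions: PPh3, DIAD, PhMe–THF, 0 → 40 °C
Reagents that add atoms: none
Why: Mitsunobu reaction of the remaining 5-OH on an ordinary secondary alcohol proceeds by SN2 inversion (4R → 4S), which puts the aryl oxygen on the ring face where the aryl carbon must later arrive.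

**Step 7**
Reactants: 11 benzyl (4S)-4-{[(2S)-7-(benzyloxy)-2-[4-(benzyloxy)phenyl]-4-oxochroman-5-yl]oxy}-2-methoxypiperidine-1-carboxylate
Product: 12 benzyl (4S)-4-{[(2S)-7-(benzyloxy)-2-[4-(benzyloxy)phenyl]-4-oxochroman-5-yl]oxy}-3,4-dihydropyridine-1(2H)-carboxylate
Conditions: TMSOTf, i-Pr2NEt, CH2Cl2, −78 → 0 °C
Reagents that add atoms: none
Why: TMSOTf ionises the N,O-acetal to the N-acyliminium ion and the amine removes H-3 (E1 elimination), giving the enecarbamate, which is now an allyl aryl ether with C-4 unchanged.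

**Step 8**
Reactants: 12 benzyl (4S)-4-{[(2S)-7-(benzyloxy)-2-[4-(benzyloxy)phenyl]-4-oxochroman-5-yl]oxy}-3,4-dihydropyridine-1(2H)-carboxylate
Product: 14 benzyl (2R)-2-[(2S)-7-(benzyloxy)-2-[4-(benzyloxy)phenyl]-5-hydroxy-4-oxochroman-6-yl]-5,6-dihydropyridine-1(2H)-carboxylate, via ortho-dienone 13 (not isolated)
Conditions: 1,2-Cl2C6H4 (degassed, 0.02 M), 150 °C, sealed tube, base-washed glassware
Reagents that add atoms: none
Why: Aromatic Claisen ([3,3]-sigmatropic) rearrangement to C-6, the only free ortho position, is suprafacial within the ring, so the (4S) ether carbon is relayed to the (2R) benzylic carbon (1,3-chirality transfer) before enolisation restores the chelated 5-OH.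

**Step 9**
Reactants: 14 benzyl (2R)-2-[(2S)-7-(benzyloxy)-2-[4-(benzyloxy)phenyl]-5-hydroxy-4-oxochroman-6-yl]-5,6-dihydropyridine-1(2H)-carboxylate
Product: 16 (2S)-5,7-dihydroxy-2-(4-hydroxyphenyl)-6-[(2R)-1-methylpiperidin-2-yl]chroman-4-one, via N-nor amine 15 (not isolated)
Conditions: H2 (1 atm), Pd/C, MeOH–EtOAc, rt; then aq. HCHO (1.5 equiv), H2, rt
Reagents that add atoms: formaldehyde, C=O
Why: Pd-catalysed hydrogenation saturates the alkene and cleaves both benzyl ethers and the Cbz group, and the freed secondary amine is methylated by reductive amination under neutral conditions that leave both stereocentres alone.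

**Compound list**
1 | ethyl (3R)-4-cyano-3-hydroxybutanoate | CCOC(=O)C[C@H](O)CC#N | starting material
2 | ethyl (3R)-5-amino-3-hydroxypentanoate | CCOC(=O)C[C@H](O)CCN | intermediate
3 | (4R)-4-hydroxypiperidin-2-one | O=C1C[C@H](O)CCN1 | intermediate
4 | (4R)-4-[(tert-butyldimethylsilyl)oxy]piperidin-2-one | O=C1C[C@H](O[Si](C)(C)C(C)(C)C)CCN1 | intermediate
5 | benzyl (4R)-4-[(tert-butyldimethylsilyl)oxy]-2-oxopiperidine-1-carboxylate | O=C1C[C@H](O[Si](C)(C)C(C)(C)C)CCN1C(=O)OCc1ccccc1 | intermediate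
6 | benzyl (4R)-4-[(tert-butyldimethylsilyl)oxy]-2-hydroxypiperidine-1-carboxylate (C-2 epimers) | OC1C[C@H](O[Si](C)(C)C(C)(C)C)CCN1C(=O)OCc1ccccc1 | intermediate
7 | benzyl (4R)-4-[(tert-butyldimethylsilyl)oxy]-2-methoxypiperidine-1-carboxylate (C-2 epimers) | COC1C[C@H](O[Si](C)(C)C(C)(C)C)CCN1C(=O)OCc1ccccc1 | intermediate
8 | benzyl (4R)-4-hydroxy-2-methoxypiperidine-1-carboxylate (C-2 epimers) | COC1C[C@H](O)CCN1C(=O)OCc1ccccc1 | intermediate
9 | (2S)-naringenin, (2S)-5,7-dihydroxy-2-(4-hydroxyphenyl)chroman-4-one | O=C1C[C@@H](c2ccc(O)cc2)Oc2cc(O)cc(O)c12 | starting material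
10 | (2S)-7-(benzyloxy)-2-[4-(benzyloxy)phenyl]-5-hydroxychroman-4-one | O=C1C[C@@H](c2ccc(OCc3ccccc3)cc2)Oc2cc(OCc3ccccc3)cc(O)c12 | intermediate
11 | benzyl (4S)-4-{[(2S)-7-(benzyloxy)-2-[4-(benzyloxy)phenyl]-4-oxochroman-5-yl]oxy}-2-methoxypiperidine-1-carboxylate (C-2 epimers) | COC1C[C@@H](Oc2cc(OCc3ccccc3)cc3c2C(=O)C[C@@H](c2ccc(OCc4ccccc4)cc2)O3)CCN1C(=O)OCc1ccccc1 | intermediate
12 | benzyl (4S)-4-{[(2S)-7-(benzyloxy)-2-[4-(benzyloxy)phenyl]-4-oxochroman-5-yl]oxy}-3,4-dihydropyridine-1(2H)-carboxylate | O=C(OCc1ccccc1)N1CC[C@H](Oc2cc(OCc3ccccc3)cc3c2C(=O)C[C@@H](c2ccc(OCc4ccccc4)cc2)O3)C=C1 | intermediate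
13 | 6H-cyclohexa-dienone tautomer of 14 (C-5 ketone, C-6 sp3 carrying the tetrahydropyridinyl group) | O=C1C[C@@H](c2ccc(OCc3ccccc3)cc2)OC2=C1C(=O)C([C@H]1C=CCCN1C(=O)OCc1ccccc1)C(OCc1ccccc1)=C2 | intermediate
14 | benzyl (2R)-2-[(2S)-7-(benzyloxy)-2-[4-(benzyloxy)phenyl]-5-hydroxy-4-oxochroman-6-yl]-5,6-dihydropyridine-1(2H)-carboxylate (C3=C4 alkene) | O=C1C[C@@H](c2ccc(OCc3ccccc3)cc2)Oc2cc(OCc3ccccc3)c([C@H]3C=CCCN3C(=O)OCc3ccccc3)c(O)c12 | intermediate
15 | (2S)-5,7-dihydroxy-2-(4-hydroxyphenyl)-6-[(2R)-piperidin-2-yl]chroman-4-one | O=C1C[C@@H](c2ccc(O)cc2)Oc2cc(O)c([C@H]3CCCCN3)c(O)c12 | intermediate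
16 | (2S)-5,7-dihydroxy-2-(4-hydroxyphenyl)-6-[(2R)-1-methylpiperidin-2-yl]chroman-4-one | CN1CCCC[C@@H]1c1c(O)cc2c(c1O)C(=O)C[C@@H](c1ccc(O)cc1)O2 | target

**Totals**
Total step count: 9. Longest linear sequence: 8 (steps 1–4, then 6–9).

**Steps most likely to fail**

Step 8 (Claisen shift). The nitrogen donor at the allyl terminus slows the concerted path, so ionisation of the vinylogous N,O-acetal or elimination of phenol 10 may compete. Fallback: set out from 12 and treat it with BF3·OEt2 in CH2Cl2 at −40 °C. The ether ionises to the conjugated N-acyliminium ion and phenol 10, which recombine by Friedel–Crafts amidoalkylation ortho to the chelated 5-OH. This ionic route no longer relays the C-4 configuration, so 14 forms together with its piperidine epimer, benzyl (2S)-2-[(2S)-7-(benzyloxy)-2-[4-(benzyloxy)phenyl]-5-hydroxy-4-oxochroman-6-yl]-5,6-dihydropyridine-1(2H)-carboxylate F4, and must be separated by chromatography. The fallback comes back to the route at 14.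

Step 6 (Mitsunobu at the chelated 5-OH). The phenol is hindered and weakly acidic, so alkylation of the hydrazide or elimination of the activated alcohol may dominate. Fallback: set out from 8 and sulfonylate it (4-nitrobenzenesulfonyl chloride, Et3N, DMAP, CH2Cl2, 0 °C) to benzyl (4R)-2-methoxy-4-{[(4-nitrophenyl)sulfonyl]oxy}piperidine-1-carboxylate F1. Displace this with the phenoxide of 10 (Cs2CO3, DMF, 25 °C) in an SN2 inversion. Keep the temperature low and check the flavanone C-2 by chiral HPLC. The fallback comes back to the route at 11.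

Step 7 (enecarbamate formation). TMSOTf may also silylate the ketone or ionise the new allylic ether. Fallback: set out from 11 and exchange methoxy for phenylthio (PhSH, BF3·OEt2, CH2Cl2, −78 °C, while the ether is still non-allylic) to give benzyl (4S)-4-{[(2S)-7-(benzyloxy)-2-[4-(benzyloxy)phenyl]-4-oxochroman-5-yl]oxy}-2-(phenylsulfanyl)piperidine-1-carboxylate F2. Oxidise with mCPBA at −78 °C to benzyl (4S)-4-{[(2S)-7-(benzyloxy)-2-[4-(benzyloxy)phenyl]-4-oxochroman-5-yl]oxy}-2-(phenylsulfinyl)piperidine-1-carboxylate F3. Warm this in toluene at 70 °C with P(OMe)3; the acid-free sulfoxide syn-elimination gives the enecarbamate. The fallback comes back to the route at 12.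

**Further compounds**
F1 | step 6 | benzyl (4R)-2-methoxy-4-{[(4-nitrophenyl)sulfonyl]oxy}piperidine-1-carboxylate | COC1C[C@H](OS(=O)(=O)c2ccc(cc2)[N+](=O)[O-])CCN1C(=O)OCc1ccccc1
F2 | step 7 | benzyl (4S)-4-{[(2S)-7-(benzyloxy)-2-[4-(benzyloxy)phenyl]-4-oxochroman-5-yl]oxy}-2-(phenylsulfanyl)piperidine-1-carboxylate | c1ccccc1SC1C[C@@H](Oc2cc(OCc3ccccc3)cc3c2C(=O)C[C@@H](c2ccc(OCc4ccccc4)cc2)O3)CCN1C(=O)OCc1ccccc1
F3 | step 7 | benzyl (4S)-4-{[(2S)-7-(benzyloxy)-2-[4-(benzyloxy)phenyl]-4-oxochroman-5-yl]oxy}-2-(phenylsulfinyl)piperidine-1-carboxylate | O=S(c1ccccc1)C1C[C@@H](Oc2cc(OCc3ccccc3)cc3c2C(=O)C[C@@H](c2ccc(OCc4ccccc4)cc2)O3)CCN1C(=O)OCc1ccccc1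
F4 | step 8 | benzyl (2S)-2-[(2S)-7-(benzyloxy)-2-[4-(benzyloxy)phenyl]-5-hydroxy-4-oxochroman-6-yl]-5,6-dihydropyridine-1(2H)-carboxylate | O=C1C[C@@H](c2ccc(OCc3ccccc3)cc2)Oc2cc(OCc3ccccc3)c([C@@H]3C=CCCN3C(=O)OCc3ccccc3)c(O)c12
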